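The earlier runs and the new flask are calculated with made-up constants; the scatter is artificial.

I was asked what share of the substrate stands as target in the green run at 15 min, a flask that began with target already in it, and what the earlier runs show about the orders and the fate of target.

| flask | substrate | partner | target | time |
|---|---|---|---|---|
| red | 0.600 M | 1.20 M |  |  |
| teal | 0.300 M | 0.900 M |  |  |
| ochre | 1.20 M | 1.20 M |  |  |
| violet | 0.600 M | 2.40 M |  |  |
| green | 0.600 M | 1.20 M | 0.480 M | 15 min |

- red run (time / min: [target] / M): 0.60: 0.010; 0.95: 0.016; 1.5: 0.029; 2.4: 0.043; 3.8: 0.090; 6.0: 0.116; 9.5: 0.145; 15: 0.159
- teal run (time / min: [target] / M): 0.60: 0; 0.95: 0.016; 1.5: 0.019; 2.4: 0.030; 3.8: 0.025; 6.0: 0.046; 9.5: 0.053; 15: 0.084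
- ochre run (time / min: [target] / M): 0.60: 0.035; 0.95: 0.053; 1.5: 0.074; 2.4: 0.119; 3.8: 0.157; 6.0: 0.211; 9.5: 0.247; 15: 0.292
- violet run (time / min: [target] / M): 0.60: 0.034; 0.95: 0.075; 1.5: 0.099; 2.4: 0.133; 3.8: 0.165; 6.0: 0.193; 9.5: 0.194; 15: 0.170

(scatter of a reading: 0.006 M)

- Overall: substrate + partner -> target.
- Constant volume, constant temperature.
- "The second partner" is partner.
- An order is taken over about fifteen percent of the charge, up and down.
- A share of target counts the target that was charged too.

* the exponent of [partner] in the starting rate at the charge of the red run (at the point where two percent of the substrate have become target)
* the exponent of [substrate] in the starting rate at the charge of the red run (at the point where two percent of the substrate have become target) (one fixed amount of target, the same in the runs compared)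
* target in the green run at 15 min, as a share of the substrate charged
* which of these the readings show (the product binds the second partner / the product reacts on with the second partner / the product decays / nothing beyond the main steps / the product binds the substrate)

In the violet run, target stood at 0.194 M at 9.5 min and at 0.170 M at 15 min, so target was being consumed. I treated this loss as pseudo-first-order: a clearing constant λ, the fraction of the target present that goes per minute, taken as proportional to [partner]. At the top of the violet curve, formation equals loss. The readings at 6.0 min and 9.5 min were level within the scatter, so I read the top as 0.194 M at 7.75 min. The violet readings rose at about 0.0660 M min⁻¹ over the first 1.5 min; I took this as the starting formation rate, which drains substrate at 0.110 min⁻¹. By my estimate, this left a formation rate of 0.0281 M min⁻¹ at the top, so λ was 0.145 min⁻¹ in the violet run. The green run has half that partner charge, so I took its clearing constant as λ = 0.0727 min⁻¹.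

The green charge matches the red one apart from the charged target, so I drew the green curve as the red curve plus a gap that starts at 0.480 M and shrinks at λ. The red readings rose at about 0.0237 M min⁻¹ over the first 3.8 min, which I took as the formation rate at the start of the green run; my loss there of 0.0349 M min⁻¹ was larger, so I drew the green curve falling from the outset. It has no knee, and the gap halves every 9.53 min. At 15 min the gap is 0.161 M above the red reading of 0.159 M, which gives a green share of 53.4%.

The forecast gave 1.8 for the partner order, 1.3 for the substrate order and 59% for the share, above my figure. It chose "the product reacts on with the second partner", saying: “Violet peaks and then falls, so target is being consumed.”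

The simulation gave orders of 1.4 and 1.1, a green share of 59.1%, and "the product reacts on with the second partner".

    substrate + partner → target (0.02454 M⁻¹ min⁻¹)
    substrate + 2 partner → target + partner (0.01308 M⁻² min⁻¹)
    target + partner → side product (0.06420 M⁻¹ min⁻¹)

Measured against the red reading, the green run kept 40.8% of its charged target as gap, where my λ of 0.0727 min⁻¹ kept 33.6%. That result corresponds to a clearing constant of 0.0598 min⁻¹. The green share stands at 59.1% because target and partner go on to side product. In the simulated green run without that step, λ is zero, the charged target stays whole, and the share reaches 125%.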